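The data stem from a simulated flask for substances that don't exist; scatter was added.

The red and green runs moved slowly after their first readings. In the red run substrate stood at 11.1 % after 0.625 d, and double product went from 23.6 % to 21.5 % by 8.00 d. So I read the late readings as a balance: dividing one rate by another removes time, and what stays is partner taken up per substrate charged.

the same everywhere: partner 0.0945 M

| flask | substrate | remark | time |
|---|---|---|---|
| red | 0.088 M | run made earlier |  |
| green | 0.14 M | run made earlier |  |
| flask | 0.063 M |  | 8.0 d |

- red (time / d: substrate / %, first product / %, double product / %): 0.625: 11.1, 3.7, 23.6; 1.67: 6.5, 1.3, 21.3; 3.00: 5.7, 1.1, 24.5; 5.00: 3.7, 0.5, 21.9; 8.00: 3.3, 0.3, 21.5; 10.0: 4.9, 0, 23.4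
- green (time / d: substrate / %, first product / %, double product / %): 1.67: 17.1, 0, 13.4; 3.00: 16.9, 1.2, 12.5; 5.00: 14.9, 0, 13.5; 6.00: 14.8, 0.8, 11.9; 8.00: 17.9, 0.1, 12.8; 10.0: 18.9, 0, 12.3

(readings scatter by 1 percentage point)

- how much substrate there is at 8.0 d, in percent of the substrate charged
- how much first product there is at 8.0 d, in percent of the substrate charged
- how much double product there is at 8.0 d, in percent of the substrate charged
- how much triple product there is at 8.0 d, in percent of the substrate charged



I built the flask up one process at a time, taking the red readings at 8.00 d as my estimate for it, since red is the nearest recipe. With just the partner chain, each step adding one partner, the unseen remainder of 74.9 % is triple product. That costs 2.68 partners per substrate, but red offers 1.07 and the flask 1.50, so the remainder can't be triple product throughout.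

Next I added a path cheap in partner, my own guess: first product meeting substrate, a pair holding two substrate units and one partner. The substrate and partner balances then give a rule. From partner taken up per substrate, subtract first product, two for each double product, and the unseen remainder divided by two, then divide by 2.50. For the flask this triple share by partner balance is 27.7 %, where I counted the whole partner charge as taken up. Red's own readings give 10.7 %. The last addition, partner left unused, would lower the share, and I counted none.

The forecast gave substrate 1.2 %, first product 0.2 %, double product 28 % and triple product 70.6 %: “The remainder, about 70%, is triple product”. My reckoning parts from it on triple product, where 27.7 % stands lower.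

The flask gave substrate 0.935 %, first product 0.120 %, double product 23.2 % and triple product 26.1 %.

    substrate + partner → first product + by-product (k = 9.70 × 10⁻⁴ L mol⁻¹ s⁻¹)
    partner + first product → double product + by-product (k = 0.00440 L mol⁻¹ s⁻¹)
    partner + double product → triple product + by-product (k = 3.00 × 10⁻⁴ L mol⁻¹ s⁻¹)
    substrate + first product → side product (k = 0.00440 L mol⁻¹ s⁻¹)

With 0.21 % of the partner left at 8.00 d, the rule on these amounts gives 26.1 %. On the neighbour charged with 0.16 M of partner, 12 % left, it gives 69.5 %, and that flask holds 69.5 %. Part of the reason for the low double product in this flask, though not the main one, is the step from substrate and first product to side product: the same flask run without that step holds 53.5 % of double product instead of 23.2 %.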